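The benzene ring carries oxygen at C2 (OH) and C4 (OMe) with only C3 between them, the signature of a cyclohexane-1,3-dione one oxidation level lower. The ring is therefore disconnected at C3–C4, at a stage where C1 and C6 are still tetrahedral. The precursor is an acyclic keto diester, dimethyl 2-acetyl-3-icosylpentanedioate, reached by cross-metathesis and a Michael addition. In one operation methoxide bonds the terminal acetyl carbon (future C3) to the carbonyl carbon of the acetate arm (future C4). This closes the only ring and puts both ring oxygens, the C1 ester and the C6 chain in their final positions. Iodine in methanol then etherifies O4 and aromatises.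

Key step: step 3

Remark: ring atoms are numbered as in the benzoate name (C1 bears CO2Me, C2 OH, C4 OMe, C6 the chain). The chain is read as unbranched icosyl (C20). The target has no stereocentre, so racemic and diastereomeric intermediates are acceptable.

Step 1
Reactants: 1 docos-1-ene; 2 methyl acrylate
Product: 3 methyl (E)-tricos-2-enoate
Conditions: 2 (3 equiv), second-generation Hoveyda–Grubbs catalyst RuCl2(SIMes)(=CH-C6H4-2-OiPr) (1 mol %), 1,4-benzoquinone (10 mol %), CH2Cl2, 40 °C
Reagents that add atoms: none
Why: Olefin cross-metathesis of an unhindered terminal alkene with an electron-poor acrylate is a reliably cross-selective pairing that should give the E-enoate under thermodynamic control, with loss of ethene as driving force, benzoquinone holding back ruthenium hydride chain-walking, and no stereocentre created.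

Step 2
Reactants: 3 methyl (E)-tricos-2-enoate; 4 methyl acetoacetate
Product: 5 dimethyl 2-acetyl-3-icosylpentanedioate (racemic mixture of diastereomers)
Conditions: 4 (3 equiv), Cs2CO3 (0.2 equiv), THF/DMF, 45 °C; aq NH4Cl
Reagents that add atoms: none
Why: Michael addition of the stabilised acetoacetate enolate to the β-carbon of the enoate, run with a catalytic weak base in a dipolar aprotic medium so that the enolate is reactive while the acetyl CH3 stays untouched and ring closure is held back; the two new stereocentres (C2 and C3 of the pentanedioate, later ring C1 and C6) form without control, which is harmless because both become aromatic carbons.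

Step 3
Reactants: 5 dimethyl 2-acetyl-3-icosylpentanedioate
Product: 7 methyl 6-icosyl-2,4-dioxocyclohexane-1-carboxylate (racemic; enolised), via sodium enolate 6 (not isolated)
Conditions: NaOMe (2 equiv, anhydrous), MeOH/THF, reflux; then 1 M HCl, 0 °C
Reagents that add atoms: none
Why: Methoxide deprotonates 5 mainly at the doubly activated C1–H, but proton exchange keeps a small share of the enolate at the acetyl CH3 (C3) available, and this carbon adds to the ester carbonyl of the acetate arm (C4); collapse of the tetrahedral adduct expels methoxide and leaves the new C3–C4 bond. The closest known reaction type is the Dieckmann-type intramolecular Claisen acylation of a 5-oxohexanoate ester, the classical entry to cyclohexane-1,3-diones and to 6-alkyl dihydroresorcylates. The single ring closes in the 6-(enolendo)-exo-trig mode, because both enolate carbons (C2 and C3) become ring members while the attacked C=O points out of the ring. No stereocentre is created: C1 and C6 are carried along as a mixture, C1 equilibrates through the enol, and both are flattened in step 4. The selectivity required is among enolate and carbonyl partners, and the substrate secures it by geometry, since C1 onto C4, C5 onto C2 or onto the C1 ester, and C3 onto the C1 ester would each give a four-membered ring. Every stage is reversible until the product, a vinylogous acid much more acidic than methanol, is trapped as 6, which draws the reversible steps, retro-Michael included, towards the ring, while methyl esters matched to methoxide make ester exchange degenerate.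

Step 4
Reactants: 7 methyl 6-icosyl-2,4-dioxocyclohexane-1-carboxylate
Product: 9 methyl 2-hydroxy-6-icosyl-4-methoxybenzoate (target), via enol ether 8 (not isolated)
Conditions: I2 (2 equiv), MeOH/ClCH2CH2Cl, 23 °C then reflux; aq Na2S2O3
Reagents that add atoms: methanol, CO
Why: Iodine in methanol is a known oxidative aromatisation of cyclohexane-1,3-diones and cyclohexenones to aryl methyl ethers: the acidic medium first turns the vinylogous acid into its methyl enol ether at the unhindered O4 (O2 stays as the ester-chelated enol next to the substituted C1), then iodination and dehydroiodination remove two hydrogens and tautomerisation gives the C2 phenol, which methanol cannot etherify.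

Compound list
1 | docos-1-ene | C=CCCCCCCCCCCCCCCCCCCCC | starting material
2 | methyl acrylate | C=CC(=O)OC | starting material
3 | methyl (E)-tricos-2-enoate | CCCCCCCCCCCCCCCCCCCC/C=C/C(=O)OC | intermediate
4 | methyl acetoacetate | CC(=O)CC(=O)OC | starting material
5 | dimethyl 2-acetyl-3-icosylpentanedioate (racemic mixture of diastereomers) | CCCCCCCCCCCCCCCCCCCCC(CC(=O)OC)C(C(C)=O)C(=O)OC | intermediate
6 | sodium 5-icosyl-4-(methoxycarbonyl)-3-oxocyclohex-1-en-1-olate (charge delocalised over O2–C2–C3–C4–O4; not isolated) | CCCCCCCCCCCCCCCCCCCCC1CC([O-])=CC(=O)C1C(=O)OC.[Na+] | intermediate
7 | methyl 6-icosyl-2,4-dioxocyclohexane-1-carboxylate (racemic; enolised) | CCCCCCCCCCCCCCCCCCCCC1CC(=O)CC(=O)C1C(=O)OC | intermediate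
8 | methyl 6-icosyl-4-methoxy-2-oxocyclohex-3-ene-1-carboxylate (racemic; not isolated) | CCCCCCCCCCCCCCCCCCCCC1CC(OC)=CC(=O)C1C(=O)OC | intermediate
9 | methyl 2-hydroxy-6-icosyl-4-methoxybenzoate | CCCCCCCCCCCCCCCCCCCCc1cc(OC)cc(O)c1C(=O)OC | target

Total step count: 4. Longest linear sequence: 4 (1 → 3 → 5 → 7 → 9).

Steps most likely to fail

Step 3.
- **Risk:** the open-chain keto diester may fragment by retro-Michael reaction, or lose its acetyl group through methoxide attack on the ketone, faster than it cyclises.
- **Fallback (sets out from 1, returns at 6 and hence 7):** donor and acceptor exchange roles. Cross-metathesis of 1 with but-3-en-2-one under the catalyst of step 1 should give (E)-tetracos-3-en-2-one F1. Dimethyl malonate and NaOMe in MeOH/THF at reflux should add to it to give dimethyl 2-(2-oxotetracosan-4-yl)propanedioate F2. In the same pot F2 closes through its ketone CH3 onto one malonate ester (C2–C3 instead of C3–C4) to the same sodium enolate 6, which is acidified to 7.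
- **Why it should be easier:** an enone is a much better acceptor than an enoate, and this adduct has no acetyl group on a doubly activated carbon to lose.

Step 4.
- **Risk:** chemoselectivity would erode through etherification of the second ring oxygen before the ring is aromatic, incomplete dehydrogenation, or iodination of the electron-rich arene.
- **Fallback (sets out from 7, returns at 9):** oxidation and methylation are separated. Bromination and dehydrobromination with Br2 (1 equiv) in DMF, 0 °C then 80 °C, should give methyl 2,4-dihydroxy-6-icosylbenzoate F3. MeI (1 equiv) and K2CO3 in acetone should then give 9.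
- **Why it should be selective:** only the free, more acidic 4-OH should be alkylated, because the 2-OH is locked in a hydrogen bond to the ester carbonyl.

Step 2.
- **Risk:** addition to a β-alkyl enoate is slow and reversible, and early ring closure would use up the catalytic base so that conversion stalls.
- **Fallback (sets out from 1 and 4, returns at 5):** the pairing is reversed so that the acetoacetate carbon sits in a doubly activated acceptor.
  - Ozonolysis of 1 (O3, CH2Cl2, −78 °C; PPh3) should give henicosanal F4.
  - Knoevenagel condensation with 4 (piperidinium acetate cat., 4 Å molecular sieves, CH2Cl2, 0 °C) should give methyl 2-acetyltricos-2-enoate F5.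
  - Mukaiyama–Michael addition of commercial 1-(tert-butyldimethylsilyloxy)-1-methoxyethene (Sc(OTf)3 cat., CH2Cl2, −78 °C) should give the silyl enol ether dimethyl 2-[1-(tert-butyldimethylsilyloxy)ethylidene]-3-icosylpentanedioate F6.
  - Dilute HCl in THF hydrolyses F6 to 5.

Further compounds
F1 | step 3 | (E)-tetracos-3-en-2-one | CCCCCCCCCCCCCCCCCCCC/C=C/C(C)=O
F2 | step 3 | dimethyl 2-(2-oxotetracosan-4-yl)propanedioate (racemic) | CCCCCCCCCCCCCCCCCCCCC(CC(C)=O)C(C(=O)OC)C(=O)OC
F3 | step 4 | methyl 2,4-dihydroxy-6-icosylbenzoate | CCCCCCCCCCCCCCCCCCCCc1cc(O)cc(O)c1C(=O)OC
F4 | step 2 | henicosanal | CCCCCCCCCCCCCCCCCCCCC=O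
F5 | step 2 | methyl 2-acetyltricos-2-enoate (mixture of alkene isomers) | CCCCCCCCCCCCCCCCCCCCC=C(C(C)=O)C(=O)OC
F6 | step 2 | dimethyl 2-[1-(tert-butyldimethylsilyloxy)ethylidene]-3-icosylpentanedioate (racemic; mixture of alkene isomers) | CCCCCCCCCCCCCCCCCCCCC(CC(=O)OC)C(C(=O)OC)=C(C)O[Si](C)(C)C(C)(C)C
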